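The pyran ring is disconnected at the aryl ether bond O1–C8a. The benzo ring carries a free C5–OH para to the C8–OMe group, and C8a is its only unsubstituted carbon: oxidation of this para-methoxyphenol to its quinone monoketal turns C8a into the β-carbon of a dienone. In one flask the (R)-tertiary alkoxide on the (Z)-alkenyl arm then adds 6-endo to C8a and loss of methanol re-aromatises, so ring closure and the C5–OH/C8–OMe pattern arise together. The precursor is a (Z)-styrenyl tertiary carbinol; C2 comes from a Sharpless epoxidation, C1′/C2′ from a boron-enolate Ireland–Claisen rearrangement, the cyclohexene from a McMurry coupling.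

Key step: step 15

Remarks on the chemistry:
- The (R,R) enantiomer of the boron controller in step 1 is assumed to be the one that delivers (2S,3S)-3; the sense is to be verified at 3, and the (S,S) reagent is used should it prove opposite.
- Chromene numbering (O1 to C8a) is used for the bicycle and primed numbers for the cyclohexene (C1′ quaternary, C2′ CHMe, C3′=C4′).

Step 1
Reactants: 1 geranyl propionate
Product: 3 (2S,3S)-3-ethenyl-2,3,7-trimethyloct-6-enoic acid, via boron ketene acetal 2 (not isolated)
Conditions: (R,R)-2-bromo-4,5-diphenyl-1,3-bis[3,5-bis(trifluoromethyl)benzenesulfonyl]-1,3,2-diazaborolidine (1.2 equiv, pre-formed), Et3N, toluene–hexane, −78 °C, then 4 °C; aqueous work-up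
Reagents that add atoms: none
Why: Enantioselective boron-enolate Ireland–Claisen rearrangement: Et3N in the non-polar medium should give the E(O) enolate (methyl cis to the allyloxy oxygen), the (E)-geranyl unit places its C3 methyl axial in the chair transition state so that the vicinal quaternary/tertiary pair forms in the (2S*,3S*) relative sense, and the C2-symmetric sulfonamide ligand on boron selects the enolate face and with it the absolute configuration.

Step 2
Reactants: 3 (2S,3S)-3-ethenyl-2,3,7-trimethyloct-6-enoic acid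
Product: 4 (3S,4S)-4-ethenyl-3,4,8-trimethylnon-7-en-2-one
Conditions: MeLi (3.5 equiv), Et2O, 0 °C to rt; inverse quench into cold 1 M HCl
Reagents that add atoms: methyllithium, [Li]C
Why: Addition of MeLi to the lithium carboxylate gives a gem-diolate that collapses to the methyl ketone only on work-up (carboxylic acid to methyl ketone), and the hindered tertiary α-hydrogen should not be removed, so C3 keeps its configuration.

Step 3
Reactants: 4 (3S,4S)-4-ethenyl-3,4,8-trimethylnon-7-en-2-one
Product: 6 (4S,5S)-4-ethenyl-4,5-dimethyl-6-oxoheptanal, via ozonide 5 (not isolated)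
Conditions: O3 (1 equiv, Sudan red end point), CH2Cl2, −78 °C; then PPh3, −78 °C to rt
Reagents that add atoms: ozone, [O-][O+]=O
Why: Chemoselective ozonolysis, in which the electron-rich trisubstituted alkene should react far faster than the neopentyl-type vinyl group, followed by reduction of the ozonide with PPh3.

Step 4
Reactants: 6 (4S,5S)-4-ethenyl-4,5-dimethyl-6-oxoheptanal
Product: 7 (5S,6R)-5-ethenyl-1,5,6-trimethylcyclohex-1-ene
Conditions: TiCl3(DME)1.5, Zn–Cu couple, DME, reflux, slow addition of 6 (high dilution)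
Reagents that add atoms: none
Why: Intramolecular McMurry coupling of the 1,6-keto aldehyde on low-valent titanium forms the trisubstituted C3′=C4′ ring alkene, while the isolated vinyl group and both stereocentres are not involved.

Step 5
Reactants: 8 but-2-yn-1-ol
Product: 10 (2Z)-3-iodobut-2-en-1-ol, via cyclic alkenylalanate 9 (not isolated)
Conditions: NaAlH2(OCH2CH2OMe)2, THF, 0 °C to rt; then I2, −78 to 0 °C
Reagents that add atoms: iodine, [I][I]
Why: Hydroxyl-directed trans-hydroalumination of the propargylic alcohol places aluminium on C3 cis to the CH2O group (five-membered alanate), and iodinolysis with retention gives the (Z)-iodide.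

Step 6
Reactants: 7 (5S,6R)-5-ethenyl-1,5,6-trimethylcyclohex-1-ene and 10 (2Z)-3-iodobut-2-en-1-ol
Product: 12 (2Z)-3-methyl-5-[(1S,2S)-1,2,3-trimethylcyclohex-3-en-1-yl]pent-2-en-1-ol, via B-alkyl-9-BBN 11 (not isolated)
Conditions: 9-BBN dimer, THF, rt; then 10, Pd(dppf)Cl2, AsPh3, Cs2CO3, DMF/H2O, rt
Reagents that add atoms: none
Why: Anti-Markovnikov hydroboration of the monosubstituted alkene with 9-BBN (the trisubstituted ring alkene is inert at this temperature) followed by B-alkyl Suzuki–Miyaura coupling, which retains the (Z) geometry of the iodide.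

Step 7
Reactants: 12 (2Z)-3-methyl-5-[(1S,2S)-1,2,3-trimethylcyclohex-3-en-1-yl]pent-2-en-1-ol
Product: 13 {(2S,3R)-3-methyl-3-[2-((1S,2S)-1,2,3-trimethylcyclohex-3-en-1-yl)ethyl]oxiran-2-yl}methanol
Conditions: Ti(OiPr)4, L-(+)-diethyl tartrate, t-BuOOH, 4 Å molecular sieves, CH2Cl2, −20 °C
Reagents that add atoms: tert-butyl hydroperoxide, CC(C)(C)OO
Why: Sharpless asymmetric epoxidation, in which L-(+)-tartrate should direct oxygen to the face of the nerol-type (Z)-allylic alcohol that gives the (2S,3R) epoxide and so fixes the future C2 of the chromene, while the ring alkene, not being allylic to a hydroxyl, does not react.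

Step 8
Reactants: 13 {(2S,3R)-3-methyl-3-[2-((1S,2S)-1,2,3-trimethylcyclohex-3-en-1-yl)ethyl]oxiran-2-yl}methanol
Product: 14 (2R,3R)-3-(chloromethyl)-2-methyl-2-{2-[(1S,2S)-1,2,3-trimethylcyclohex-3-en-1-yl]ethyl}oxirane
Conditions: PPh3, CCl4, NaHCO3 (cat.), reflux
Reagents that add atoms: carbon tetrachloride, ClC(Cl)(Cl)Cl
Why: Appel chlorination of the primary alcohol under buffered conditions leaves the trisubstituted epoxide and both its stereocentres intact (the descriptor at the CH carbon changes only because chlorine changes the priorities).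

Step 9
Reactants: 14 (2R,3R)-3-(chloromethyl)-2-methyl-2-{2-[(1S,2S)-1,2,3-trimethylcyclohex-3-en-1-yl]ethyl}oxirane
Product: 15 (3R)-3-methyl-5-[(1S,2S)-1,2,3-trimethylcyclohex-3-en-1-yl]pent-1-yn-3-ol
Conditions: n-BuLi (3.5 equiv), THF, −40 to −20 °C; H2O
Reagents that add atoms: none
Why: Base-induced double elimination of a 2,3-epoxy chloride (α-deprotonation, epoxide opening to a chlorovinyl alkoxide, dehydrochlorination) gives the terminal alkyne, and because the tertiary C–O bond is never broken the carbinol keeps the (R) configuration.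

Step 10
Reactants: 16 2,3,4-trimethoxyphenol
Product: 17 6-iodo-2,3,4-trimethoxyphenol
Conditions: N-iodosuccinimide, i-Pr2NH (cat.), CH2Cl2, 0 °C
Reagents that add atoms: N-iodosuccinimide, O=C1CCC(=O)N1I
Why: Electrophilic aromatic iodination directed ortho to the phenol hydroxyl (the para position is blocked and the amine catalyst favours the position next to OH), which places the halogen on the future C4a.

Step 11
Reactants: 17 6-iodo-2,3,4-trimethoxyphenol
Product: 18 tert-butyl(6-iodo-2,3,4-trimethoxyphenoxy)dimethylsilane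
Conditions: TBSCl, imidazole, DMF, rt
Reagents that add atoms: tert-butyldimethylsilyl chloride, CC(C)(C)[Si](C)(C)Cl
Why: Silylation of the phenol, which masks the ortho oxygen so that it cannot add to the alkyne (benzofuran formation) in the coupling step.

Step 12
Reactants: 15 (3R)-3-methyl-5-[(1S,2S)-1,2,3-trimethylcyclohex-3-en-1-yl]pent-1-yn-3-ol and 18 tert-butyl(6-iodo-2,3,4-trimethoxyphenoxy)dimethylsilane
Product: 19 (3R)-1-{2-[(tert-butyldimethylsilyl)oxy]-3,4,5-trimethoxyphenyl}-3-methyl-5-[(1S,2S)-1,2,3-trimethylcyclohex-3-en-1-yl]pent-1-yn-3-ol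
Conditions: Pd(PPh3)2Cl2 (cat.), CuI (cat.), Et3N, THF, 45 °C
Reagents that add atoms: none
Why: Sonogashira coupling of the aryl iodide with the terminal alkyne, which tolerates the free tertiary propargylic alcohol and joins the two fragments at the future C4–C4a bond.

Step 13
Reactants: 19 (3R)-1-{2-[(tert-butyldimethylsilyl)oxy]-3,4,5-trimethoxyphenyl}-3-methyl-5-[(1S,2S)-1,2,3-trimethylcyclohex-3-en-1-yl]pent-1-yn-3-ol
Product: 20 (1Z,3R)-1-{2-[(tert-butyldimethylsilyl)oxy]-3,4,5-trimethoxyphenyl}-3-methyl-5-[(1S,2S)-1,2,3-trimethylcyclohex-3-en-1-yl]pent-1-en-3-ol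
Conditions: H2 (1 atm), Pd/CaCO3 poisoned with Pb(OAc)2 (Lindlar catalyst), quinoline, EtOAc, rt
Reagents that add atoms: none
Why: Lindlar semihydrogenation (syn delivery of H2 on poisoned palladium) gives the (Z)-alkene that later holds the carbinol oxygen within reach of the ring, and the trisubstituted ring alkene should not be reduced.

Step 14
Reactants: 20 (1Z,3R)-1-{2-[(tert-butyldimethylsilyl)oxy]-3,4,5-trimethoxyphenyl}-3-methyl-5-[(1S,2S)-1,2,3-trimethylcyclohex-3-en-1-yl]pent-1-en-3-ol
Product: 21 6-[(1Z,3R)-3-hydroxy-3-methyl-5-((1S,2S)-1,2,3-trimethylcyclohex-3-en-1-yl)pent-1-en-1-yl]-2,3,4-trimethoxyphenol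
Conditions: Bu4NF, THF, 0 °C; pH 7 buffer; used at once
Reagents that add atoms: none
Why: Fluoride-induced cleavage of the aryl silyl ether under non-acidic conditions, which avoids ionisation of the tertiary allylic alcohol and its dehydrative closure onto the phenol oxygen.

Step 15
Reactants: 21 6-[(1Z,3R)-3-hydroxy-3-methyl-5-((1S,2S)-1,2,3-trimethylcyclohex-3-en-1-yl)pent-1-en-1-yl]-2,3,4-trimethoxyphenol
Product: 24 (2R)-6,7,8-trimethoxy-2-methyl-2-{2-[(1S,2S)-1,2,3-trimethylcyclohex-3-en-1-yl]ethyl}-2H-chromen-5-ol (target), via quinone monoketal 22 (not isolated), via Michael adduct dienolate 23 (not isolated)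
Conditions: PhI(OAc)2 (1.05 equiv), MeOH, −20 °C; aq. NaHCO3 work-up, crude dienone into THF; KOt-Bu (1.1 equiv), −40 to 0 °C; then pyridinium p-toluenesulfonate (2 equiv), 0 °C to rt, in the dark
Reagents that add atoms: methanol, CO (supplies the second methoxy group of the ketal in 22; one of the two ketal methoxy groups is kept as C8–OMe)
Why: PhI(OAc)2 oxidises the para-methoxyphenol to a phenoxenium equivalent that methanol captures at the methoxy-bearing para carbon (oxidative dearomatisation to quinone monoketal 22), which turns C8a from an arene C–H into the β-carbon of a cross-conjugated dienone. Deprotonation of the tertiary alcohol then triggers an intramolecular oxa-Michael addition, a 6-endo-trig closure of the pyran ring in which O1 bonds to C8a, and the stoichiometric base pulls this reversible addition over to the stabilised dienolate 23. Mild acid protonates 23 and ionises the allylic ketal at C8, and loss of methanol and of the C8a proton re-aromatises the ring; the closest known reaction types are conjugate addition of oxygen nucleophiles to quinone monoketals and acid-mediated aromatisation of such adducts to 3-substituted 4-methoxyphenols. No permanent stereocentre is created: C2 (R) stems from step 7 and its C–O bond is never broken, and the C8a centre of 23 disappears on aromatisation. The step needs site selectivity for C8a over 1,2-addition to the C5 carbonyl and over attack ortho to oxygen, which is secured because the (Z)-alkene holds the alkoxide next to C8a, basic activation directs the nucleophile to the β-carbon, hemiketal formation is reversible and only the C8a adduct can aromatise. The ketal carries the C8 methyl ether through the redox change, so C5–OH and C8–OMe should emerge already differentiated.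

Compound list
1 | (2E)-3,7-dimethylocta-2,6-dien-1-yl propanoate (geranyl propionate) | CCC(=O)OC/C=C(\C)CCC=C(C)C | starting material
2 | E(O) boron ketene acetal of 1 on the (4R,5R)-4,5-diphenyl-1,3-bis[3,5-bis(trifluoromethyl)benzenesulfonyl]-1,3,2-diazaborolidine | C/C=C(\OC/C=C(\C)CCC=C(C)C)OB1N(S(=O)(=O)c2cc(cc(c2)C(F)(F)F)C(F)(F)F)[C@H](c2ccccc2)[C@@H](c2ccccc2)N1S(=O)(=O)c1cc(cc(c1)C(F)(F)F)C(F)(F)F | intermediate
3 | (2S,3S)-3-ethenyl-2,3,7-trimethyloct-6-enoic acid | C=C[C@](C)(CCC=C(C)C)[C@H](C)C(O)=O | intermediate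
4 | (3S,4S)-4-ethenyl-3,4,8-trimethylnon-7-en-2-one | C=C[C@](C)(CCC=C(C)C)[C@H](C)C(C)=O | intermediate
5 | ozonide (1,2,4-trioxolane) of the trisubstituted alkene of 4, trioxolane CH centre undefined | CC1(C)OOC(CC[C@@](C)(C=C)[C@H](C)C(C)=O)O1 | intermediate
6 | (4S,5S)-4-ethenyl-4,5-dimethyl-6-oxoheptanal | O=CCC[C@@](C)(C=C)[C@H](C)C(C)=O | intermediate
7 | (5S,6R)-5-ethenyl-1,5,6-trimethylcyclohex-1-ene | C=C[C@]1(C)CCC=C(C)[C@H]1C | intermediate
8 | but-2-yn-1-ol | CC#CCO | starting material
9 | sodium cyclic (Z)-alkenylalanate from 8 (aluminium on C3, cis to CH2O) | CC1=CCO[Al-]1(OCCOC)OCCOC.[Na+] | intermediate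
10 | (2Z)-3-iodobut-2-en-1-ol | OC/C=C(/C)I | intermediate
11 | 9-BBN adduct at the terminal vinyl carbon of 7 (ring stereocentres as in 7) | C(C[C@]1(C)CCC=C(C)[C@H]1C)B1C2CCCC1CCC2 | intermediate
12 | (2Z)-3-methyl-5-[(1S,2S)-1,2,3-trimethylcyclohex-3-en-1-yl]pent-2-en-1-ol | OC/C=C(/C)CC[C@]1(C)CCC=C(C)[C@H]1C | intermediate
13 | {(2S,3R)-3-methyl-3-[2-((1S,2S)-1,2,3-trimethylcyclohex-3-en-1-yl)ethyl]oxiran-2-yl}methanol | OC[C@@H]1O[C@]1(C)CC[C@]2(C)CCC=C(C)[C@H]2C | intermediate
14 | (2R,3R)-3-(chloromethyl)-2-methyl-2-{2-[(1S,2S)-1,2,3-trimethylcyclohex-3-en-1-yl]ethyl}oxirane | ClC[C@@H]1O[C@]1(C)CC[C@]2(C)CCC=C(C)[C@H]2C | intermediate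
15 | (3R)-3-methyl-5-[(1S,2S)-1,2,3-trimethylcyclohex-3-en-1-yl]pent-1-yn-3-ol | C#C[C@](C)(O)CC[C@]1(C)CCC=C(C)[C@H]1C | intermediate
16 | 2,3,4-trimethoxyphenol | COc1ccc(O)c(OC)c1OC | starting material
17 | 6-iodo-2,3,4-trimethoxyphenol | COc1cc(I)c(O)c(OC)c1OC | intermediate
18 | tert-butyl(6-iodo-2,3,4-trimethoxyphenoxy)dimethylsilane | COc1cc(I)c(O[Si](C)(C)C(C)(C)C)c(OC)c1OC | intermediate
19 | (3R)-1-{2-[(tert-butyldimethylsilyl)oxy]-3,4,5-trimethoxyphenyl}-3-methyl-5-[(1S,2S)-1,2,3-trimethylcyclohex-3-en-1-yl]pent-1-yn-3-ol | COc1cc(C#C[C@](C)(O)CC[C@]2(C)CCC=C(C)[C@H]2C)c(O[Si](C)(C)C(C)(C)C)c(OC)c1OC | intermediate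
20 | (1Z,3R)-1-{2-[(tert-butyldimethylsilyl)oxy]-3,4,5-trimethoxyphenyl}-3-methyl-5-[(1S,2S)-1,2,3-trimethylcyclohex-3-en-1-yl]pent-1-en-3-ol | COc1cc(/C=C\[C@](C)(O)CC[C@]2(C)CCC=C(C)[C@H]2C)c(O[Si](C)(C)C(C)(C)C)c(OC)c1OC | intermediate
21 | 6-[(1Z,3R)-3-hydroxy-3-methyl-5-((1S,2S)-1,2,3-trimethylcyclohex-3-en-1-yl)pent-1-en-1-yl]-2,3,4-trimethoxyphenol | COc1cc(/C=C\[C@](C)(O)CC[C@]2(C)CCC=C(C)[C@H]2C)c(O)c(OC)c1OC | intermediate
22 | 6-[(1Z,3R)-3-hydroxy-3-methyl-5-((1S,2S)-1,2,3-trimethylcyclohex-3-en-1-yl)pent-1-en-1-yl]-2,3,4,4-tetramethoxycyclohexa-2,5-dien-1-one (quinone monoketal) | O=C1C(/C=C\[C@](C)(O)CC[C@]2(C)CCC=C(C)[C@H]2C)=CC(OC)(OC)C(OC)=C1OC | intermediate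
23 | potassium (2R)-6,7,8,8-tetramethoxy-2-methyl-2-{2-[(1S,2S)-1,2,3-trimethylcyclohex-3-en-1-yl]ethyl}-8,8a-dihydro-2H-chromen-5-olate (C8a epimers) | [K+].[O-]C1=C2C=C[C@@](C)(CC[C@]3(C)CCC=C(C)[C@H]3C)OC2C(OC)(OC)C(OC)=C1OC | intermediate
24 | (2R)-6,7,8-trimethoxy-2-methyl-2-{2-[(1S,2S)-1,2,3-trimethylcyclohex-3-en-1-yl]ethyl}-2H-chromen-5-ol | COc1c(O)c2c(c(OC)c1OC)O[C@](C)(CC[C@]1(C)CCC=C(C)[C@H]1C)C=C2 | target

Total step count: 15. Longest linear sequence: 12 steps (steps 1–4, 6–9, 12–15).

Steps most likely to fail, each with a fallback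

1. Step 15. The oxidation may take another course (spirocyclisation of the tertiary alcohol onto the ipso carbon, or over-oxidation of the product phenol), the hindered alkoxide may not add to the ketal-flanked C8a, or the adduct may revert instead of aromatising. Fallback, setting out from 17 (with 15) and returning at 24: the aryl C–O bond is made by palladium-catalysed etherification of an aryl bromide.
   - Iodophenol 17 is brominated at its last free position (N-bromosuccinimide, MeCN, 0 °C) to 5-bromo-6-iodo-2,3,4-trimethoxyphenol F1.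
   - Silylation (TBSCl, imidazole) gives the silyl ether F2.
   - Sonogashira coupling with 15 at the C–I bond only (Pd(PPh3)2Cl2, CuI, Et3N, rt) gives the bromo aryl alkyne F3.
   - Lindlar semihydrogenation gives the (Z)-alkene F4.
   - Pd(OAc)2 with a bulky di-tert-butyl(biaryl)phosphine and Cs2CO3 in toluene at 70 °C closes the pyran ring by intramolecular Buchwald–Hartwig-type coupling of the tertiary alcohol with the aryl bromide, giving the silyl-protected chromene F5.
   - Bu4NF then gives 24.

2. Step 1. Enolisation with the boron controller may be slow or give incomplete E(O) or facial control, and the rearrangement of the hindered ester may stall. Fallback, setting out from 1 and returning at 3: diastereocontrol without reagent control, followed by resolution.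
   - Ester 1 is converted with LDA and Me3SiCl in THF (−78 °C to rt) into the (E)-trimethylsilyl ketene acetal F6, which rearranges through the same chair to the racemic trimethylsilyl ester F7.
   - Hydrolysis gives the racemic acid, that is 3 together with its enantiomer (2R,3R)-3-ethenyl-2,3,7-trimethyloct-6-enoic acid F8.
   - Acid 3 is separated by crystallisation of its (S)-1-phenylethylammonium salt F9 (or with the antipodal amine, whichever gives the less soluble salt of 3) and set free with dilute acid.

3. Step 4. Lewis-acidic titanium may epimerise C5 of 6, or pinacol and aldol pathways may compete with deoxygenation. Fallback, setting out from 3 and returning at 12: the ring is closed by metathesis after the vinyl group has been used up.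
   - Acid 3 is converted (carbonyldiimidazole, then MeNHOMe·HCl) into the Weinreb amide F10.
   - Hydroboration with 9-BBN gives the B-alkyl borane F11, which is coupled with 10 as in step 6 to the hydroxy amide F12.
   - MeMgBr gives the hydroxy methyl ketone F13.
   - Methylenation with Ph3P=CH2 gives the triene alcohol F14.
   - Ring-closing metathesis with the second-generation Grubbs catalyst, between the isopropenyl group and the isopropylidene terminus with loss of 2-methylpropene, should give 12.

Further compounds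
F1 | step 15 | 5-bromo-6-iodo-2,3,4-trimethoxyphenol | COc1c(Br)c(I)c(O)c(OC)c1OC
F2 | step 15 | (5-bromo-6-iodo-2,3,4-trimethoxyphenoxy)(tert-butyl)dimethylsilane | COc1c(Br)c(I)c(O[Si](C)(C)C(C)(C)C)c(OC)c1OC
F3 | step 15 | bromo aryl alkyne: 6-bromo analogue of 19 | COc1c(Br)c(C#C[C@](C)(O)CC[C@]2(C)CCC=C(C)[C@H]2C)c(O[Si](C)(C)C(C)(C)C)c(OC)c1OC
F4 | step 15 | (Z)-alkene: 6-bromo analogue of 20 | COc1c(Br)c(/C=C\[C@](C)(O)CC[C@]2(C)CCC=C(C)[C@H]2C)c(O[Si](C)(C)C(C)(C)C)c(OC)c1OC
F5 | step 15 | 5-O-tert-butyldimethylsilyl ether of 24 | COc1c(O[Si](C)(C)C(C)(C)C)c2c(c(OC)c1OC)O[C@](C)(CC[C@]1(C)CCC=C(C)[C@H]1C)C=C2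
F6 | step 1 | (E)-trimethylsilyl ketene acetal of 1 | C/C=C(\OC/C=C(\C)CCC=C(C)C)O[Si](C)(C)C
F7 | step 1 | trimethylsilyl ester of racemic 3 (one enantiomer drawn) | C=C[C@](C)(CCC=C(C)C)[C@H](C)C(=O)O[Si](C)(C)C
F8 | step 1 | (2R,3R)-3-ethenyl-2,3,7-trimethyloct-6-enoic acid (enantiomer of 3) | C=C[C@@](C)(CCC=C(C)C)[C@@H](C)C(O)=O
F9 | step 1 | (S)-1-phenylethylammonium salt of 3 | C=C[C@](C)(CCC=C(C)C)[C@H](C)C([O-])=O.C[C@H]([NH3+])c1ccccc1
F10 | step 4 | N-methoxy-N-methyl amide of 3 | C=C[C@](C)(CCC=C(C)C)[C@H](C)C(=O)N(C)OC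
F11 | step 4 | 9-BBN adduct at the terminal vinyl carbon of F10 | C(C[C@](C)(CCC=C(C)C)[C@H](C)C(=O)N(C)OC)B1C2CCCC1CCC2
F12 | step 4 | hydroxy Weinreb amide from coupling of F11 with 10 | OC/C=C(/C)CC[C@](C)(CCC=C(C)C)[C@H](C)C(=O)N(C)OC
F13 | step 4 | hydroxy methyl ketone from F12 | OC/C=C(/C)CC[C@](C)(CCC=C(C)C)[C@H](C)C(C)=O
F14 | step 4 | triene alcohol from methylenation of F13 | OC/C=C(/C)CC[C@](C)(CCC=C(C)C)[C@H](C)C(C)=C
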